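Two questions are asked of the flasks delta, zeta, theta and alpha: how much complex with two exchanged stands at the end of each, and what shape that row has.

| setting | Saturday's | Tuesday's | Monday's | delta | zeta | theta | alpha |
|---|---|---|---|---|---|---|---|
| starting complex | 0.86 mM (in portions, 4) | 6.5 mM (in portions, 4) | 35 mM (in portions, 4) | 1.2 mM (in portions, 4) | 3.0 mM (in portions, 4) | 10 mM (in portions, 4) | 30 mM (in portions, 4) |
| incoming ligand | 18 mM | 18 mM | 18 mM | 18.0 mM | 18.0 mM | 18.0 mM | 18.0 mM |
| remark | run made earlier; portions every 4.0 min | run made earlier; portions every 4.0 min | run made earlier; portions every 4.0 min | the portions of starting complex follow each other after 4.0 min, the first at the start | the portions of starting complex follow each other after 4.0 min, the first at the start | the portions of starting complex follow each other after 4.0 min, the first at the start | the portions of starting complex follow each other after 4.0 min, the first at the start |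
| time |  |  |  | 1.5 h | 1.5 h | 1.5 h | 1.5 h |

| Saturday's: time / min | Saturday's: complex with two exchanged / % | Tuesday's: time / min | Tuesday's: complex with two exchanged / % | Monday's: time / min | Monday's: complex with two exchanged / % |
|---|---|---|---|---|---|
| 8.00 | 0 | 5.00 | 0 | 5.00 | 0.6 |
| 20.0 | 1.9 | 12.0 | 0.5 | 12.0 | 0.5 |
| 40.0 | 8.3 | 25.0 | 2.0 | 25.0 | 1.5 |
| 60.0 | 15.0 | 60.0 | 11.0 | 60.0 | 2.2 |

(readings scatter by 0.5 percentage points)

- "hardly changes" means that all values lie within two and a half points (for a concentration: within two and a half percent of the largest)

- [complex with two exchanged] at the end for delta, zeta, theta, alpha, in this order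
- the shape of the row from first to last (hardly changes / rises, then falls / falls all the way / rises all the way / falls, then rises)

One number folds the charges together: alpha's load 1.67, the whole charge of starting complex over the charge of incoming ligand. It tells how far the incoming ligand stretches, since each complex with two exchanged costs two of it. Delta stands at 0.0667, zeta at 0.167 and theta at 0.556.

At the low end, Saturday's flask has a load of 0.0478. Extending its last slope gives, by my reckoning, 25.1% at 1.5 h, so delta should hold about 0.301 mM. At the high end, Monday's flask has a load of 1.94. Its starting complex exceeds its incoming ligand, which makes the ligand the limiting reagent, and it reads 2.2% at 60.0 min.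

To join the ends, take amounts at 60.0 min: Tuesday's flask, at a load of 0.361, reads 0.715 mM and Monday's reads 0.770 mM, close for readings that scatter by 0.5 percentage points. If the curve is a hump symmetric on a logarithmic scale, equal heights on either side put its top midway, at a load of 0.838, or 15.1 mM. Theta and alpha stand on either side of this top, and alpha is farther from it than theta, by a factor of 1.99 against 1.51, so the row should rise, then fall.

One number is not enough, though. At 25.0 min, Monday's flask reads 0.525 mM, more than the 0.130 mM read in Tuesday's. Time therefore counts too, and the top is a reading for 60.0 min.

The forecast gives 0.29 mM, 0.66 mM, 1.5 mM and 1.05 mM, with the shape rises, then falls, on the ground that “the amount saturates”. It puts the peak near 10 mM, lower than my top, but the shape is the same.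

    starting complex + incoming ligand ⇌ leaving ligand + complex with one exchanged (K = 20.0, k = 1.80 /M/min)
    complex with one exchanged + incoming ligand ⇌ leaving ligand + complex with two exchanged (K = 1.00, k = 0.360 /M/min)
    starting complex ⇌ dormant form (K = 1.50, k = 0.00340 /min)

The flasks give 0.306 mM, 0.684 mM, 1.44 mM and 1.16 mM: rises, then falls, the forecast's shape. The row turns at 15 mM, a load of 0.816. The load also reckons the incoming ligand left: one, less the load times the sum of the share with one exchanged and twice the share with two exchanged. For alpha, the load of 1.67 with 45.9% and 3.87% leaves 10.6%, and the flask holds 10.6%. For theta, 61.1% and 14.4% leave 50.1%, and the flask holds 50.1%.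

The runs were generated by integration on assumed constants, noise included.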